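In a one-step world a recipe has one yield, and the order of charging does not enter. The first chemist holds that view here: east repeats the green recipe, green read 15.6% side product A at 90.0 min, so he puts east, north-east and west together at that figure, within the margin.

| setting | green | grey | ochre | blue | east | north-east | west |
|---|---|---|---|---|---|---|---|
| substrate | 0.20 M | 0.20 M | 0.20 M | 0.30 M | 0.20 M | 0.20 M (fed, over 40 min) | 0.20 M |
| partner | 0.70 equiv | 0.47 equiv | 1 equiv | 0.70 equiv | 0.700 equiv | 0.700 equiv | 0.700 equiv (fed, over 40 min) |
| remark | run made earlier | run made earlier | run made earlier | run made earlier | everything together at the start | all else is in the flask from the start; the feed brings no volume worth counting | all else is in the flask from the start; the feed brings no volume worth counting |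
| time |  |  |  |  | 1.5 h | 1.5 h | 1.5 h |

| run | time / min | side product A / % | target / % |
|---|---|---|---|
| green | 8.00 | 2.5 | 32.4 |
| green | 12.0 | 4.1 | 36.7 |
| green | 20.0 | 6.6 | 39.3 |
| green | 30.0 | 9.9 | 39.6 |
| green | 50.0 | 13.0 | 40.2 |
| green | 90.0 | 15.6 | 42.0 |
| grey | 6.00 | 1.7 | 30.8 |
| grey | 10.0 | 3.0 | 37.8 |
| grey | 15.0 | 4.2 | 42.0 |
| grey | 25.0 | 6.6 | 44.2 |
| grey | 40.0 | 8.3 | 46.2 |
| grey | 80.0 | 11.3 | 48.5 |
| ochre | 12.0 | 6.0 | 31.7 |
| ochre | 25.0 | 9.9 | 34.2 |
| ochre | 40.0 | 13.4 | 34.4 |
| ochre | 50.0 | 14.6 | 34.6 |
| ochre | 60.0 | 15.0 | 35.1 |
| ochre | 80.0 | 16.7 | 34.2 |
| blue | 6.00 | 2.3 | 25.8 |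
| blue | 20.0 | 7.3 | 35.1 |
| blue | 30.0 | 9.2 | 37.0 |
| blue | 50.0 | 10.7 | 36.6 |
| blue | 80.0 | 12.6 | 38.1 |

(scatter of a reading: 0.5 percentage points)

- the numbers in the tables scatter by 0.5 percentage points (one standard deviation)
- steps that have been proposed: substrate -> target; substrate <-> intermediate A; substrate + partner -> intermediate B; partner + intermediate A -> side product A; partner + intermediate B -> side product B; intermediate B <-> intermediate C

1. the flask that comes out highest in amount of side product A, in percent of the substrate charged, or "all alike" when all lie within 1.5 percentage points (east / north-east / west / all alike)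
2. side product A at the end, in percent of the substrate charged, east
3. side product A at the end, in percent of the substrate charged, north-east
4. side product A at the end, in percent of the substrate charged, west

The second chemist objects. On the proposed steps, target and intermediate A both leave substrate without partner, each first order. Divide one rate by the other and substrate cancels, whatever its curve, so the integral is a straight line: a selectivity factor that a feed leaves untouched, the way back set aside. Side product A over target reads 0.233 in grey, 0.371 in green and, higher still, 0.488 at the end of ochre. Ochre's side product A is still rising between its last two readings, from 15.0% to 16.7%, so I take this ochre figure as a low estimate of the pool ratio: substrate sent to intermediate A per unit of target.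

My reckoning: with the partner route shut, target and pool share the charge, and the ratio puts the pool at 32.8%, twice green's reading. That is a mark for west, not a forecast of it.

The forecast sides with the second chemist and puts west lower than my mark: east 15.7%, north-east 14%, west 23%, highest west, on the ground that “Partner is therefore saved and arrives when A is abundant.”

West gives 27.6%, above east at 15.3% and north-east at 15.0%. East and north-east differ by 0.30 percentage points, under the margin, so at this recipe the first chemist's view holds for side product A when substrate is fed. Applied to west's target of 57.8%, the pool ratio gives 28.2%, and west's side product A plus intermediate A stand at 33.2%, above that low estimate.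

    substrate → target (k = 0.0875 min⁻¹)
    substrate ⇌ intermediate A (K = 14.0, k = 0.0604 min⁻¹)
    substrate + partner → intermediate B (k = 0.767 M⁻¹ min⁻¹)
    partner + intermediate A → side product A (k = 0.313 M⁻¹ min⁻¹)
    partner + intermediate B → side product B (k = 0.173 M⁻¹ min⁻¹)
    intermediate B ⇌ intermediate C (K = 1.10, k = 0.00805 min⁻¹)

North-east with 1.80 equiv partner ends at 25.6% target, so the ratio gives a low estimate of 12.5% for its pool. That flask computes to 15.9% side product A, with 0.723% intermediate A beside it.

The earlier runs and the new flask were computed with made-up constants; the scatter is artificial.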